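**Retrosynthetic overview**

1. The route rests on ring C of the flavone: O1 is an aryl ether oxygen on C8a of ring A, and C8a is ortho to C4a, which carries the C4 carbonyl. The O1–C8a bond can therefore be closed by displacing a carbonyl-activated fluoride from ring A.
2. Key disconnections, both made in step 10: C3–C4 (C-aroylation of a ketone enolate) and O1–C8a (intramolecular SNAr). C2, C3 and the C3 prenyl group come from the ring B homoprenyl ketone 10; C4 and ring A come from the fluorobenzoyl chloride 16.
3. Ring order: rings A and B are bought as benzenes; ring C is the only ring formed (step 10).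
4. Ketone 10 comes from 2,4-dimethoxybenzaldehyde (Dakin oxidation, O-allylation, Vilsmeier formylation, homoprenyl Grignard addition, oxidation). Acid chloride 16 comes from 5-fluororesorcinol (O-allylation, Vilsmeier formylation, Pinnick oxidation, chlorination).
5. One Pd-catalysed deallylation frees the three phenols and leaves the two methyl ethers and the C-prenyl group in place.

Key step: step 10

Assumption: 5-fluororesorcinol is taken as a commercial starting material. Ring A is built from it by electrophilic formylation because twofold alkoxide substitution on a 2,4,6-trifluorobenzoate cannot be relied on to give the 2,4-dialkoxy-6-fluoro isomer free of the 2,6-dialkoxy-4-fluoro isomer.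

**Route**

Step 1
Reactants: 1 2,4-dimethoxybenzaldehyde
Product: 3 2,4-dimethoxyphenol, via 2,4-dimethoxyphenyl formate 2 (not isolated)
Conditions: mCPBA, CH2Cl2, 0 °C → rt; aq NaHCO3 wash; then K2CO3 (cat.), MeOH, rt
Reagents that add atoms: mCPBA, O=C(OO)c1cccc(Cl)c1
Why: Baeyer–Villiger (Dakin-type) oxidation, in which the electron-rich 2,4-dimethoxyphenyl group migrates in the Criegee intermediate and the resulting aryl formate is cleaved by base-catalysed methanolysis.

Step 2
Reactants: 3 2,4-dimethoxyphenol
Product: 4 1-(allyloxy)-2,4-dimethoxybenzene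
Conditions: allyl bromide, K2CO3, acetone, reflux
Reagents that add atoms: allyl bromide, C=CCBr
Why: Williamson ether synthesis, the phenoxide being alkylated on oxygen by the SN2-reactive allyl bromide.

Step 3
Reactants: 4 1-(allyloxy)-2,4-dimethoxybenzene
Product: 6 5-(allyloxy)-2,4-dimethoxybenzaldehyde, via aryl iminium salt 5 (not isolated)
Conditions: POCl3, DMF, 0 → 50 °C; then H2O
Reagents that add atoms: DMF, CN(C)C=O; water, O
Why: Vilsmeier–Haack formylation at C5 of 4, the only free position para to one methoxy group and ortho to the other (C3 lies between two methoxy groups and is hindered, C6 is activated by the allyloxy group alone), as in the formylation of 1,2,4-trimethoxybenzene; the allyl ether is inert to POCl3/DMF at this temperature.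

Step 4
Reactants: 6 5-(allyloxy)-2,4-dimethoxybenzaldehyde; 7 5-bromo-2-methylpent-2-ene
Product: 9 1-[5-(allyloxy)-2,4-dimethoxyphenyl]-5-methylhex-4-en-1-ol (racemic), via 4-methylpent-3-enylmagnesium bromide 8 (not isolated)
Conditions: 7, Mg, I2 (cat.), THF, rt → 40 °C; then 6, THF, 0 °C → rt; sat. aq NH4Cl
Reagents that add atoms: none
Why: Grignard addition of the homoprenyl reagent to a non-enolisable aldehyde; the carbinol centre forms as a racemate and is removed by the oxidation in step 5.

Step 5
Reactants: 9 1-[5-(allyloxy)-2,4-dimethoxyphenyl]-5-methylhex-4-en-1-ol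
Product: 10 1-[5-(allyloxy)-2,4-dimethoxyphenyl]-5-methylhex-4-en-1-one
Conditions: Dess–Martin periodinane (DMP), NaHCO3, CH2Cl2, 0 °C → rt
Reagents that add atoms: none
Why: Dess–Martin oxidation of a secondary benzylic alcohol, buffered with NaHCO3 so that acetic acid cannot ionise the electron-rich benzylic alcohol; the alkenes and the allyl ether are not touched.

Step 6
Reactants: 11 5-fluororesorcinol (5-fluorobenzene-1,3-diol)
Product: 12 1,3-bis(allyloxy)-5-fluorobenzene
Conditions: allyl bromide (excess), K2CO3, DMF, 60 °C
Reagents that add atoms: allyl bromide, C=CCBr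
Why: twofold Williamson ether synthesis on the two equivalent phenols.

Step 7
Reactants: 12 1,3-bis(allyloxy)-5-fluorobenzene
Product: 14 2,4-bis(allyloxy)-6-fluorobenzaldehyde, via aryl iminium salt 13 (not isolated)
Conditions: POCl3, DMF, 0 → 80 °C; then H2O
Reagents that add atoms: DMF, CN(C)C=O; water, O
Why: Vilsmeier–Haack formylation at C4 (equivalent to C6) of 12, para to one allyloxy group and ortho to the other, because resorcinol diethers are not substituted between their two oxygens (C2) and the small ortho fluorine offers little hindrance.

Step 8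
Reactants: 14 2,4-bis(allyloxy)-6-fluorobenzaldehyde
Product: 15 2,4-bis(allyloxy)-6-fluorobenzoic acid
Conditions: NaClO2, NaH2PO4, 2-methyl-2-butene (large excess), t-BuOH/H2O, rt
Reagents that add atoms: sodium chlorite, [Na+].[O-]Cl=O
Why: Pinnick (Lindgren) oxidation of the aldehyde by chlorous acid, with 2-methyl-2-butene scavenging the hypochlorous acid so that the allyl ethers and the electron-rich ring are not chlorinated.

Step 9
Reactants: 15 2,4-bis(allyloxy)-6-fluorobenzoic acid
Product: 16 2,4-bis(allyloxy)-6-fluorobenzoyl chloride
Conditions: (COCl)2, DMF (cat.), CH2Cl2, 0 °C → rt; evaporate, use crude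
Reagents that add atoms: oxalyl chloride, ClC(=O)C(Cl)=O
Why: acid chloride formation through the DMF-derived chloroiminium catalyst, which gives only gaseous by-products so that the moisture-sensitive chloride can be used without purification.

Step 10
Reactants: 10 1-[5-(allyloxy)-2,4-dimethoxyphenyl]-5-methylhex-4-en-1-one; 16 2,4-bis(allyloxy)-6-fluorobenzoyl chloride
Product: 19 5,7-bis(allyloxy)-2-[5-(allyloxy)-2,4-dimethoxyphenyl]-3-(3-methylbut-2-enyl)chromen-4-one, via lithium enolate 17 (not isolated), via 2-prenyl 1,3-diketone 18 (not isolated)
Conditions: 10 (2 equiv), LiN(SiMe3)2 (2 equiv), toluene/THF, −78 °C; 16 (1 equiv), −78 → 0 °C; evaporate; then K2CO3, DMF, 90 °C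
Reagents that add atoms: none
Why: Deprotonation of 10 at its only enolisable position gives lithium enolate 17, which attacks the acid chloride through carbon (C3–C4 bond) to give diketone 18; 18 is far more acidic than 10 and is deprotonated at once by a second equivalent of 17, which is why 10 is used in twofold amount and its surplus recovered. In K2CO3/DMF the diketone enolate oxygen on the ring B side adds to the fluorine-bearing carbon of ring A (O1–C8a bond), the Meisenheimer intermediate is stabilised by the ortho C4 carbonyl, and loss of fluoride gives the chromone. The closest known reaction type is the one-pot synthesis of flavones and 2,3-disubstituted chromones from ketone enolates and 2-fluorobenzoyl chlorides (Claisen-type C-acylation followed by intramolecular SNAr). Ring C closes as a six-membered ring by intramolecular addition–elimination at the aromatic C–F carbon, and no stereocentre is formed. The step needs C- over O-acylation, which the tightly coordinated lithium enolate in toluene favours, and displacement of fluoride rather than an allyloxy group, which follows from fluoride being much the better leaving group in SNAr and from the six-membered transition state reaching only the C–F carbon; both allyloxy groups are meta to fluorine and so do not feed electron density onto the carbons that carry the negative charge.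

Step 11
Reactants: 19 5,7-bis(allyloxy)-2-[5-(allyloxy)-2,4-dimethoxyphenyl]-3-(3-methylbut-2-enyl)chromen-4-one
Product: 20 Artoindonesianin R
Conditions: Pd(PPh3)4 (cat.), morpholine (excess), THF, rt → 40 °C
Reagents that add atoms: none
Why: Tsuji–Trost-type deallylation, in which zerovalent palladium ionises each allyl aryl ether to a π-allyl palladium complex and a phenoxide and morpholine traps the allyl unit irreversibly; the prenyl group is bound through carbon and cannot ionise, and the methyl ethers are inert.

**Compound list**

1 | 2,4-dimethoxybenzaldehyde | COc1ccc(C=O)c(OC)c1 | starting material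
2 | 2,4-dimethoxyphenyl formate | O=COc1ccc(OC)cc1OC | intermediate (not isolated)
3 | 2,4-dimethoxyphenol | COc1ccc(O)c(OC)c1 | intermediate
4 | 1-(allyloxy)-2,4-dimethoxybenzene | C=CCOc1ccc(OC)cc1OC | intermediate
5 | N-{[5-(allyloxy)-2,4-dimethoxyphenyl]methylidene}-N-methylmethanaminium dichlorophosphate | C[N+](C)=Cc1cc(OCC=C)c(OC)cc1OC.[O-]P(=O)(Cl)Cl | intermediate (not isolated)
6 | 5-(allyloxy)-2,4-dimethoxybenzaldehyde | O=Cc1cc(OCC=C)c(OC)cc1OC | intermediate
7 | 5-bromo-2-methylpent-2-ene | CC(C)=CCCBr | starting material
8 | 4-methylpent-3-enylmagnesium bromide | CC(C)=CCC[Mg]Br | intermediate (not isolated)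
9 | 1-[5-(allyloxy)-2,4-dimethoxyphenyl]-5-methylhex-4-en-1-ol (racemic) | CC(C)=CCCC(O)c1cc(OCC=C)c(OC)cc1OC | intermediate
10 | 1-[5-(allyloxy)-2,4-dimethoxyphenyl]-5-methylhex-4-en-1-one | CC(C)=CCCC(=O)c1cc(OCC=C)c(OC)cc1OC | intermediate
11 | 5-fluororesorcinol (5-fluorobenzene-1,3-diol) | Oc1cc(O)cc(F)c1 | starting material
12 | 1,3-bis(allyloxy)-5-fluorobenzene | C=CCOc1cc(F)cc(OCC=C)c1 | intermediate
13 | N-{[2,4-bis(allyloxy)-6-fluorophenyl]methylidene}-N-methylmethanaminium dichlorophosphate | C[N+](C)=Cc1c(F)cc(OCC=C)cc1OCC=C.[O-]P(=O)(Cl)Cl | intermediate (not isolated)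
14 | 2,4-bis(allyloxy)-6-fluorobenzaldehyde | O=Cc1c(F)cc(OCC=C)cc1OCC=C | intermediate
15 | 2,4-bis(allyloxy)-6-fluorobenzoic acid | OC(=O)c1c(F)cc(OCC=C)cc1OCC=C | intermediate
16 | 2,4-bis(allyloxy)-6-fluorobenzoyl chloride | O=C(Cl)c1c(F)cc(OCC=C)cc1OCC=C | intermediate
17 | lithium (Z)-1-[5-(allyloxy)-2,4-dimethoxyphenyl]-5-methylhexa-1,4-dien-1-olate (Z expected; geometry of no consequence) | [Li]O/C(=C\CC=C(C)C)c1cc(OCC=C)c(OC)cc1OC | intermediate (not isolated)
18 | 1-[2,4-bis(allyloxy)-6-fluorophenyl]-3-[5-(allyloxy)-2,4-dimethoxyphenyl]-2-(3-methylbut-2-enyl)propane-1,3-dione (racemic, enolisable centre) | CC(C)=CCC(C(=O)c1cc(OCC=C)c(OC)cc1OC)C(=O)c1c(F)cc(OCC=C)cc1OCC=C | intermediate (not isolated)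
19 | 5,7-bis(allyloxy)-2-[5-(allyloxy)-2,4-dimethoxyphenyl]-3-(3-methylbut-2-enyl)chromen-4-one | O=c1c(CC=C(C)C)c(-c2cc(OCC=C)c(OC)cc2OC)oc2cc(OCC=C)cc(OCC=C)c12 | intermediate
20 | Artoindonesianin R, 5,7-dihydroxy-2-(5-hydroxy-2,4-dimethoxyphenyl)-3-(3-methylbut-2-enyl)chromen-4-one (no stereocentres) | COc1cc(OC)c(-c2oc3cc(O)cc(O)c3c(=O)c2CC=C(C)C)cc1O | target

**Step count**

Total steps: 11. Longest linear sequence: 7 steps (steps 1–5, 10, 11).

**Steps most likely to fail**

1. Step 10. The hindered, electron-rich, doubly ortho-substituted acid chloride may acylate the enolate on oxygen, or react too slowly, so that enol ester and unchanged ketone result instead of the C-acylated diketone. The fallback sets out from 10 and from aldehyde 14, which the route already makes, and replaces the acylation by an aldol addition, which can only form the carbon–carbon bond. The lithium enolate 17 (LiN(SiMe3)2, THF, −78 °C) would be added to 14 and quenched cold to give 3-[2,4-bis(allyloxy)-6-fluorophenyl]-1-[5-(allyloxy)-2,4-dimethoxyphenyl]-3-hydroxy-2-(3-methylbut-2-enyl)propan-1-one F1 as a diastereomer mixture of no consequence. Dess–Martin oxidation of the β-hydroxy ketone would give diketone 18, now isolated. K2CO3 in DMF at 90 °C would then close ring C, and the route is rejoined at 19.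

2. Step 7. The fluorine-deactivated ring may formylate sluggishly, and at the temperature then needed the acid set free may begin to cleave the allyl ethers. The fallback sets out from 12 and uses a more reactive electrophile at low temperature, then a carboxylation. NBS in MeCN at 0 °C should brominate the same position (para to one allyloxy group, ortho to fluorine) to give 1,5-bis(allyloxy)-2-bromo-3-fluorobenzene F2. Bromine–lithium exchange with n-BuLi in THF at −78 °C, kept cold so that the ortho-fluoroaryllithium does not lose lithium fluoride, followed by CO2 and acidic work-up, would give acid 15 directly. The route is rejoined at 15 and step 8 is not needed.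

3. Step 11. The π-allyl palladium intermediates may C-allylate the freed, phloroglucinol-like ring A at C6 or C8, or the threefold cleavage may stop short. The fallback sets out from 19 and avoids allyl cation equivalents. Isomerisation of the three allyl ethers with [Ir(cod)(PMePh2)2]PF6 (activated with H2, then purged) in THF at rt, which leaves the trisubstituted prenyl alkene alone, would give 2-[2,4-dimethoxy-5-(prop-1-enyloxy)phenyl]-3-(3-methylbut-2-enyl)-5,7-bis(prop-1-enyloxy)chromen-4-one F3. Hydrolysis of the enol ethers with dilute HCl in acetone/water at rt would give the target, and the route is rejoined at 20.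

**Further compounds**

F1 | step 10 | 3-[2,4-bis(allyloxy)-6-fluorophenyl]-1-[5-(allyloxy)-2,4-dimethoxyphenyl]-3-hydroxy-2-(3-methylbut-2-enyl)propan-1-one (diastereomer mixture, racemic) | CC(C)=CCC(C(O)c1c(F)cc(OCC=C)cc1OCC=C)C(=O)c1cc(OCC=C)c(OC)cc1OC
F2 | step 7 | 1,5-bis(allyloxy)-2-bromo-3-fluorobenzene | C=CCOc1cc(F)c(Br)c(OCC=C)c1
F3 | step 11 | 2-[2,4-dimethoxy-5-((E)-prop-1-enyloxy)phenyl]-3-(3-methylbut-2-enyl)-5,7-bis((E)-prop-1-enyloxy)chromen-4-one (E expected; geometry of no consequence) | C/C=C/Oc1cc(O/C=C/C)c2c(c1)oc(-c1cc(O/C=C/C)c(OC)cc1OC)c(CC=C(C)C)c2=O
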